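A direct plan would join two molecules of 3-bromo-4,5-dimethoxybenzaldehyde A1 at their formyl carbons to the racemic carbinol A2, would deoxygenate it to the tetramethyl ether A3, and would cleave the four methyl ethers with BBr3. Its weakest steps would be:
- the union of the two formyl carbons, because one of two identical aldehydes must act as a carbanion equivalent beside two aryl bromides;
- the deoxygenation, a step spent only on erasing the oxygen and the stereocentre that the coupling made;
- the fourfold demethylation, which needs excess harsh Lewis acid, risks partial cleavage and sets an air-sensitive bis-catechol free in a corrosive work-up.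

The route would rest on the C5–O bonds of both catechols, traced back to formyl groups, and on buying the CH2–CH2 bridge inside 1,2-bis(4-hydroxyphenyl)ethane. In each ring the C4 oxygen lies para to the bridge carbon C1, so its two ortho positions are exactly C3 (Br) and C5 (OH). Both rings would therefore be elaborated at the same time, two-directionally, by ortho-formylation, ortho-bromination and a twofold Dakin oxidation that exchanges each C5–CHO bond for C5–OH. No benzylic C–C coupling, no deoxygenation and no ether cleavage would remain, no protecting group would be used, and the air-sensitive catechols would appear only in the last flask.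

Key step: step 3

Assumption: 1,2-bis(4-hydroxyphenyl)ethane (4,4'-dihydroxybibenzyl, 4,4'-ethylenediphenol) is taken as a catalogue bisphenol.

Step 1
Reactants: 1 1,2-bis(4-hydroxyphenyl)ethane
Product: 3 5,5'-(ethane-1,2-diyl)bis(2-hydroxybenzaldehyde), via bis(hydroxymethyl)bisphenol 2 (not isolated)
Conditions: MgCl2 (4.4 equiv), Et3N (4.4 equiv), (CH2O)n (7 equiv), THF, reflux; then 1 M HCl
Reagents that add atoms: paraformaldehyde (as formaldehyde), C=O
Why: Magnesium-mediated ortho-formylation of a phenol (Casnati–Skattebøl type), in which the magnesium phenoxide ArOMgCl delivers bound formaldehyde through a six-membered transition state only to the carbon ortho to oxygen, the benzylic alkoxide ArCH2OMgCl (2) is oxidised by hydride transfer to a second formaldehyde (Oppenauer type), and the chelated salicylaldehyde is deactivated so that each ring should stop at one formyl group.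

Step 2
Reactants: 3 5,5'-(ethane-1,2-diyl)bis(2-hydroxybenzaldehyde)
Product: 4 5,5'-(ethane-1,2-diyl)bis(3-bromo-2-hydroxybenzaldehyde)
Conditions: Br2 (2.1 equiv), NaOAc (2.2 equiv), AcOH/CH2Cl2, 10 °C to rt, dark
Reagents that add atoms: bromine, BrBr
Why: Electrophilic aromatic bromination directed by the phenol to its only free ortho position (para is held by the bridge, the other ortho by CHO), with NaOAc buffering HBr and ionic conditions in the dark sparing the benzylic CH2 groups and the aldehydes.

Step 3
Reactants: 4 5,5'-(ethane-1,2-diyl)bis(3-bromo-2-hydroxybenzaldehyde)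
Product: 6 1,2-bis(3-bromo-4,5-dihydroxyphenyl)ethane, via bis(aryl formate) 5 (not isolated)
Conditions: 30% aq H2O2 (2.4 equiv), NaOH (2.2 equiv), degassed THF/H2O, 0 °C to rt, argon; then aq Na2SO3, 1 M HCl to pH 2, work-up under argon
Reagents that add atoms: hydrogen peroxide, OO
Why: Hydroperoxide anion adds to each formyl carbon, and in the tetrahedral adduct the aryl group shifts from carbon to oxygen with loss of hydroxide, giving aryl formate 5 that hydroxide hydrolyses to the catechol and formate. This is the Dakin oxidation of ortho-hydroxybenzaldehydes, a Baeyer–Villiger-type 1,2-shift, run twice on one molecule. No ring is closed and no stereocentre is formed; the target is achiral. The selectivity needed is aryl over hydride migration, and the ortho-phenoxide of each ring secures it by making the migrating carbon electron-rich. The place of the new hydroxyl is fixed by the formyl carbon, so the 3-bromo-4,5-dihydroxy pattern should arise without isomers, while the aryl bromides and the CH2–CH2 bridge are inert to peroxide. Near-stoichiometric peroxide, one equivalent of base per formyl group (so that the formic acid set free returns the mixture to near neutrality), low temperature, exclusion of air and an acidic quench should keep the catechols from over-oxidation.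

Compound list

1 | 1,2-bis(4-hydroxyphenyl)ethane (4,4'-dihydroxybibenzyl) | Oc1ccc(CCc2ccc(O)cc2)cc1 | starting material
2 | 1,2-bis[4-hydroxy-3-(hydroxymethyl)phenyl]ethane (present as its magnesium salt) | OCc1cc(CCc2ccc(O)c(CO)c2)ccc1O | intermediate (not isolated)
3 | 5,5'-(ethane-1,2-diyl)bis(2-hydroxybenzaldehyde) | O=Cc1cc(CCc2ccc(O)c(C=O)c2)ccc1O | intermediate
4 | 5,5'-(ethane-1,2-diyl)bis(3-bromo-2-hydroxybenzaldehyde) | O=Cc1cc(CCc2cc(Br)c(O)c(C=O)c2)cc(Br)c1O | intermediate
5 | ethane-1,2-diylbis(3-bromo-2-hydroxy-5,1-phenylene) diformate (present as its phenoxide) | O=COc1cc(CCc2cc(Br)c(O)c(OC=O)c2)cc(Br)c1O | intermediate (not isolated)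
6 | 1,2-bis(3-bromo-4,5-dihydroxyphenyl)ethane (achiral) | Oc1cc(CCc2cc(O)c(O)c(Br)c2)cc(Br)c1O | target

Total step count: 3. Longest linear sequence: 3.

Steps most likely to fail

Step 3. The newly formed electron-rich catechols could be oxidised further by alkaline peroxide or air (quinone formation, ring cleavage), or hydride could migrate in place of aryl and give carboxylic acids. Fallback, setting out from 4 and coming back at 6: both phenols would be capped with MOMCl and i-Pr2NEt in CH2Cl2 to give 5,5'-(ethane-1,2-diyl)bis[3-bromo-2-(methoxymethoxy)benzaldehyde] F1. A Baeyer–Villiger oxidation with mCPBA in CH2Cl2 over NaHCO3 would then give ethane-1,2-diylbis[3-bromo-2-(methoxymethoxy)-5,1-phenylene] diformate F2 under non-basic conditions in which no free catechol meets the oxidant. HCl in degassed MeOH under argon would remove formates and acetals together to give 6.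

Step 1. The twofold formylation could stop after one ring, or phenol–formaldehyde condensation could lead to diarylmethane oligomers, both aggravated by poor solubility of the bis(magnesium phenoxide). Fallback, setting out from 1 and coming back at 3: NaH and MOMCl in DMF would give 1,2-bis[4-(methoxymethoxy)phenyl]ethane F3. Directed ortho-lithiation with n-BuLi and TMEDA in Et2O at 0 °C would give 1,2-bis[3-lithio-4-(methoxymethoxy)phenyl]ethane F4, and a DMF quench followed by water would give 5,5'-(ethane-1,2-diyl)bis[2-(methoxymethoxy)benzaldehyde] F5. Warming F5 with 3 M HCl in THF would cleave the acetals to give 3.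

Step 2. Low solubility of 3 could cause uneven bromination (one ring only), and bromine could also attack the benzylic positions or oxidise the aldehydes. Fallback, setting out from 1 and coming back at 4: bromine would be introduced first, on the more soluble and more reactive bisphenol, with NBS (2.05 equiv) and p-TsOH (10 mol%) in MeOH at rt, to give 1,2-bis(3-bromo-4-hydroxyphenyl)ethane F6. The magnesium-mediated ortho-formylation (MgCl2, Et3N, (CH2O)n, THF, reflux; then 1 M HCl) would then act on the single free ortho position of each ring and pass through 1,2-bis[3-bromo-4-hydroxy-5-(hydroxymethyl)phenyl]ethane F7 to 4.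

Further compounds

F1 | step 3 | 5,5'-(ethane-1,2-diyl)bis[3-bromo-2-(methoxymethoxy)benzaldehyde] | COCOc1c(Br)cc(CCc2cc(Br)c(OCOC)c(C=O)c2)cc1C=O
F2 | step 3 | ethane-1,2-diylbis[3-bromo-2-(methoxymethoxy)-5,1-phenylene] diformate | COCOc1c(Br)cc(CCc2cc(Br)c(OCOC)c(OC=O)c2)cc1OC=O
F3 | step 1 | 1,2-bis[4-(methoxymethoxy)phenyl]ethane | COCOc1ccc(CCc2ccc(OCOC)cc2)cc1
F4 | step 1 | 1,2-bis[3-lithio-4-(methoxymethoxy)phenyl]ethane | [Li]c1cc(CCc2ccc(OCOC)c([Li])c2)ccc1OCOC
F5 | step 1 | 5,5'-(ethane-1,2-diyl)bis[2-(methoxymethoxy)benzaldehyde] | COCOc1ccc(CCc2ccc(OCOC)c(C=O)c2)cc1C=O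
F6 | step 2 | 1,2-bis(3-bromo-4-hydroxyphenyl)ethane | Oc1ccc(CCc2ccc(O)c(Br)c2)cc1Br
F7 | step 2 | 1,2-bis[3-bromo-4-hydroxy-5-(hydroxymethyl)phenyl]ethane | OCc1cc(CCc2cc(Br)c(O)c(CO)c2)cc(Br)c1O
A1 | direct plan | 3-bromo-4,5-dimethoxybenzaldehyde | COc1cc(C=O)cc(Br)c1OC
A2 | direct plan | rac-1,2-bis(3-bromo-4,5-dimethoxyphenyl)ethan-1-ol | OC(Cc1cc(Br)c(OC)c(OC)c1)c1cc(Br)c(OC)c(OC)c1
A3 | direct plan | 1,2-bis(3-bromo-4,5-dimethoxyphenyl)ethane | COc1cc(CCc2cc(OC)c(OC)c(Br)c2)cc(Br)c1OC
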